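## The problem

Atom labels used throughout: ring A is the 4-hydroxy-3,5-dimethoxyphenyl ring, ring B the 4-carboxy-2,6-dimethoxyphenyl ring, C7 the ketone carbon on C1 of ring A, C8 the stereocentre, C9 the hydroxymethyl carbon.

The target 12 is acyclic. A three-carbon chain joins the two rings: C7 is bonded to ring A, and C8 carries H, C9 and the ether oxygen to C4 of ring B. No ring has to be closed, so the task is the order in which the ring A–C7 bond, the C8–O–ring B ether and the oxidation level of C7 are introduced.

C8 is (S) and is the only stereocentre. Nothing else in the molecule can induce it, so it must come from an enantiopure building block. The ether to the doubly ortho-substituted phenol oxygen of ring B must then be made with full control of configuration.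

Once C7 is a ketone, C8 is alpha to an aryl ketone and bears an aryloxy group, so it epimerizes through the enol. The C9 hydroxyl is then beta to the carbonyl, so base also opens retro-aldol loss of formaldehyde and dehydration. The free phenol, free benzoic acid and primary alcohol add polarity and rule out late protecting-group work in base.

The feature that opens a short route is that C7 is para to the free phenolic O–H on C4 of ring A. Two-electron oxidation of that phenol is relayed through the ring to C7 as a para-quinone methide. The C7 oxygen can therefore be installed last, from water, on precursor 9, in which C8 is still an ordinary, configurationally stable ether carbon.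

## Retrosynthesis

**12 to 9 (C7=O bond).** The two C–O bonds of the ketone are cut, leaving CH2 at C7. The neighbouring cuts, C7–C8 (aldol) and ring A–C7 (acyl coupling), both create the labile alpha-aryloxy ketone, or a throw-away C7 stereocentre, before protecting groups are removed. Here the ketone appears in the last operation and is never handled again. Precursor 9 has no carbonyl next to C8 and no group that base or acid can damage. The forward step must oxidize only the ring A phenol, pass through quinone methide 10 and benzylic alcohol 11, add water and not lose the C8 proton, and stop at the ketone. The descriptor changes from (2R) in 9 to (S) in 12 only because C7 gains priority over C9; the spatial arrangement is unchanged.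

**9 to 8 (three O–benzyl bonds).** The phenol of ring A, the C9 hydroxyl and the carboxyl are masked as benzyl ether, benzyl ether and benzyl ester. One neutral hydrogenolysis frees all three, and 8 contains nothing else that hydrogen can reduce. A methyl ester with a silyl ether would need two extra deprotections. The forward step must cleave the slower primary alkyl benzyl ether as well as the other two.

**8 to 5 + 7 (C8–O bond to ring B).** The ether is cut at the alkyl side and formed by Mitsunobu displacement with inversion, from secondary alcohol 5 and phenol 7. The aryl-side cut (nucleophilic aromatic substitution on a ring B fluoride) is unattractive because the carbon is flanked by two methoxy groups and activated only by one para ester. Both partners are simple: 5 has one stereocentre and 7 already has the full ring B substitution. The forward reaction must give clean inversion at a secondary carbon with a hindered but acidic phenol.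

**5 to 2 + 3, through 4 (ring A C1–C7 bond).** The aryl–CH2 bond is cut to aryl Grignard 4 and the terminal carbon of (S)-benzyl glycidyl ether 3. The stereocentre of 3 is not touched in the opening, so purchased enantiopurity is passed on unchanged: (S)-3 gives (S)-5, and the later inversion gives (R) at C8 of 8. Asymmetric dihydroxylation of an allylarene would be longer and typically less selective for this substitution pattern. The forward reaction must attack only the terminal epoxide carbon.

**7 to 6 and 2 to 1 (O–benzyl bonds).** Benzyl ester 7 comes from syringic acid 6 by selective carboxylate alkylation. Aryl bromide 2 comes from 4-bromo-2,6-dimethoxyphenol 1 by phenol benzylation, which is needed before a Grignard reagent can be formed.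

## Roads not taken

**Alternative 1:** The cut is the bond from the ether oxygen to C4 of ring B, with ring B not yet aromatic.
- Forward key step: Rh2(OAc)4 (divalent rhodium) decomposes diazo dione A1 in the presence of the bis-silylated secondary alcohol A2, and the carbenoid inserts into the O–H bond to give enol ether A3.
- Merits: the hindered ether forms with retention and with no substitution at C8, so inversion, elimination and aryl participation are not an issue.
- Weak points: the hydroxyl of A2 sits between two bulky silyloxy groups, and insertion must outrun Wolff rearrangement of the cyclic diazo dione. After A3, ring B still has to be dehydrogenated and methylated twice. The C7 carbinol stereocentre of A2 is made only to be oxidized away. That oxidation and the final deprotections take place with the labile ketone present. The step count would be roughly double.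
- Comparison: on the C8–O bond this road is safer than the Mitsunobu step of the chosen plan. The chosen plan sets against it a one-step ether formation from 7, which already has the finished ring B, and six steps overall.

**Alternative 2:** The cut is the C7–C8 bond.
- Forward key step: the dibutylboron Z-enolate (Bu2BOTf, i-Pr2NEt) of aryloxyacetyl imide A4 adds to aldehyde A5 to give syn aldol A6.
- Merits: the carbon–carbon bond and the C8 configuration are set in one auxiliary-controlled step of a very reliable type, and every later operation has close analogy.
- Weak points: A4 takes about three steps to make. The C7 carbinol centre of A6 is created and then destroyed. The auxiliary must be removed reductively beside a benzoate ester. The secondary benzylic hydroxyl must be oxidized selectively beside the primary one. The final hydrogenolysis is run on the alpha-aryloxy ketone, where carbonyl reduction and epimerization are possible. About nine steps result.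
- Comparison: in predictability of the key bond formation this road is clearly ahead of the chosen plan. The chosen plan is three steps shorter, builds no disposable stereocentre, and never carries the ketone through a further reaction.

**Alternative 3:** The cut is the ring A C1–C7 bond at the ketone oxidation level.
- Forward key step: thioester A7 couples with boronic acid A8 under Pd2(dba)3 (zerovalent palladium), tri(2-furyl)phosphine and CuTC (copper thiophene-2-carboxylate, monovalent copper) to give protected ketone A9.
- Merits: the ketone forms under neutral, base-free conditions, convergently, with no redox adjustment at C7.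
- Weak points: C8 is alpha to a carboxyl-level carbon in every intermediate leading to A7, and it bears an aryloxy group and a beta-silyloxy leaving group, so each step risks racemization or elimination. The ether to the hindered phenol must still be made, now at a more elimination-prone carbon. Three acid-labile groups must come off after the ketone is in place. Copper carboxylate is needed in stoichiometric amount. About nine to ten steps result.
- Comparison: A9 arises from a coupling with good analogy, whereas the chosen key step extends known phenol oxidations to a new setting. The chosen plan answers with a C8 centre that stays unactivated until the very last step, and with a much shorter sequence.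

Key step: step 6

Remark on the chemistry: 1, 6 and enantiopure 3 are taken as purchased. Both C7 epimers of 11 converge on 12, so the face of water addition to 10 does not matter.

## Route

Step 1
Reactants: 1 4-bromo-2,6-dimethoxyphenol
Product: 2 2-(benzyloxy)-5-bromo-1,3-dimethoxybenzene
Conditions: BnBr, K2CO3, DMF, rt
Reagents that add atoms: benzyl bromide, BrCc1ccccc1
Why: Williamson ether synthesis; the phenoxide, although flanked by two methoxy groups, is readily alkylated by a benzylic bromide in a dipolar aprotic solvent, and the aryl bromide is inert.

Step 2
Reactants: 2 2-(benzyloxy)-5-bromo-1,3-dimethoxybenzene; 3 (2S)-2-[(benzyloxy)methyl]oxirane [(S)-benzyl glycidyl ether]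
Product: 5 (2S)-1-(benzyloxy)-3-[4-(benzyloxy)-3,5-dimethoxyphenyl]propan-2-ol, via arylmagnesium bromide 4 (not isolated)
Conditions: Mg (1,2-dibromoethane-activated), THF, reflux; then CuI (copper iodide, 10 mol %), 3, THF, −30 → 0 °C; aq. NH4Cl
Reagents that add atoms: magnesium, [Mg] (held only in intermediate 4; none remains in 5)
Why: Grignard formation followed by copper-catalysed epoxide opening; the arylcopper species attacks the unhindered terminal carbon, so the stereocentre of 3 is not involved and 5 keeps the (S) configuration, while copper catalysis outpaces halohydrin formation by magnesium bromide.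

Step 3
Reactants: 6 syringic acid (4-hydroxy-3,5-dimethoxybenzoic acid)
Product: 7 benzyl 4-hydroxy-3,5-dimethoxybenzoate
Conditions: BnBr (1.05 equiv), KHCO3, DMF, 40 °C
Reagents that add atoms: benzyl bromide, BrCc1ccccc1
Why: Carboxylate O-alkylation; hydrogencarbonate deprotonates the acid but not the much less acidic phenol, so only the carboxylate is alkylated and the phenol needed for step 4 stays free.

Step 4
Reactants: 5 (2S)-1-(benzyloxy)-3-[4-(benzyloxy)-3,5-dimethoxyphenyl]propan-2-ol; 7 benzyl 4-hydroxy-3,5-dimethoxybenzoate
Product: 8 benzyl 4-{[(2R)-1-(benzyloxy)-3-[4-(benzyloxy)-3,5-dimethoxyphenyl]propan-2-yl]oxy}-3,5-dimethoxybenzoate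
Conditions: PPh3, DIAD, THF, 0 °C → rt
Reagents that add atoms: none
Why: Mitsunobu etherification; the para-ester makes phenol 7 acidic enough to protonate the betaine, and its phenoxide displaces the oxyphosphonium group of 5 by SN2 with inversion, turning the (S)-carbinol into the (R)-aryl ether that has the spatial arrangement of the target at C8.

Step 5
Reactants: 8 benzyl 4-{[(2R)-1-(benzyloxy)-3-[4-(benzyloxy)-3,5-dimethoxyphenyl]propan-2-yl]oxy}-3,5-dimethoxybenzoate
Product: 9 4-{[(2R)-1-hydroxy-3-(4-hydroxy-3,5-dimethoxyphenyl)propan-2-yl]oxy}-3,5-dimethoxybenzoic acid
Conditions: H2 (1 atm), Pd/C (palladium on carbon, 10 %), EtOAc/MeOH, rt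
Reagents that add atoms: none
Why: Catalytic hydrogenolysis cleaves the benzyl ester, the aryl benzyl ether and the primary alkyl benzyl ether in one operation; the C8–O–aryl ether is not benzylic, nothing else is reducible, and the neutral conditions leave C8 untouched.

Step 6
Reactants: 9 4-{[(2R)-1-hydroxy-3-(4-hydroxy-3,5-dimethoxyphenyl)propan-2-yl]oxy}-3,5-dimethoxybenzoic acid
Product: 12 4-{[(2S)-3-hydroxy-1-(4-hydroxy-3,5-dimethoxyphenyl)-1-oxopropan-2-yl]oxy}-3,5-dimethoxybenzoic acid (CNP0511559.2), via quinone methide 10 (not isolated), via benzylic alcohol 11 (not isolated)
Conditions: graphite anode, Pt cathode, undivided cell, constant current (about 2 mA cm−2, 4.0–4.4 F mol−1), LiClO4 (0.1 M), MeCN/H2O 3:1, AcOH (2 vol %), 15–20 °C; then dilute aq. HCl, EtOAc extraction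
Reagents that add atoms: water, O
Why: The ring A phenol is the most easily oxidized group; loss of two electrons and two protons (through the phenoxyl radical and either benzylic proton loss from the ring cation or disproportionation of two radicals) should give para-quinone methide 10, with the oxidation relayed to C7 because C7 is para to the phenol oxygen. Water, helped by acetic acid, adds to C7 of 10 to give para-hydroxybenzylic alcohol 11 as both C7 epimers. A second two-electron oxidation of 11 by the same relay, with loss of the C7 proton, gives ketone 12 after proton shift. The closest known reaction type is the anodic or DDQ oxidation of para-alkylphenols through quinone methides to benzylic alcohols and para-hydroxyaryl ketones, and 10 is the same kind of beta-aryloxy quinone methide that is known to add water to give arylglycerol beta-aryl ethers. No ring closes and no stereocentre is created; C8 keeps its arrangement and is renamed (S) only because C7 now outranks C9. Site selectivity is secured by the phenol: ring B has no free phenol and carries a carboxyl, and the primary alcohol oxidizes only at much higher potential. Hydration of 10 must beat loss of the C8 proton, which would give an enol ether and erase the stereocentre; the water-rich, weakly acidic, base-free medium favours hydration, and acetic acid also buffers the cathode so that no hydroxide reaches the base-labile product. The reaction should stop at 12 because a para-acylphenol is harder to oxidize, and the charge is limited to about four electrons per molecule.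

## Compound list

1 | 4-bromo-2,6-dimethoxyphenol | COc1cc(Br)cc(OC)c1O | starting material
2 | 2-(benzyloxy)-5-bromo-1,3-dimethoxybenzene | COc1cc(Br)cc(OC)c1OCc1ccccc1 | intermediate
3 | (2S)-2-[(benzyloxy)methyl]oxirane [(S)-benzyl glycidyl ether] | C(OCc1ccccc1)[C@@H]1CO1 | starting material
4 | [4-(benzyloxy)-3,5-dimethoxyphenyl]magnesium bromide (formed in the flask, not isolated) | COc1cc([Mg]Br)cc(OC)c1OCc1ccccc1 | intermediate
5 | (2S)-1-(benzyloxy)-3-[4-(benzyloxy)-3,5-dimethoxyphenyl]propan-2-ol | COc1cc(C[C@@H](COCc2ccccc2)O)cc(OC)c1OCc1ccccc1 | intermediate
6 | syringic acid (4-hydroxy-3,5-dimethoxybenzoic acid) | COc1cc(C(=O)O)cc(OC)c1O | starting material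
7 | benzyl 4-hydroxy-3,5-dimethoxybenzoate | COc1cc(C(=O)OCc2ccccc2)cc(OC)c1O | intermediate
8 | benzyl 4-{[(2R)-1-(benzyloxy)-3-[4-(benzyloxy)-3,5-dimethoxyphenyl]propan-2-yl]oxy}-3,5-dimethoxybenzoate | COc1cc(C[C@H](COCc2ccccc2)Oc2c(OC)cc(C(=O)OCc3ccccc3)cc2OC)cc(OC)c1OCc1ccccc1 | intermediate
9 | 4-{[(2R)-1-hydroxy-3-(4-hydroxy-3,5-dimethoxyphenyl)propan-2-yl]oxy}-3,5-dimethoxybenzoic acid | COc1cc(C[C@H](CO)Oc2c(OC)cc(C(=O)O)cc2OC)cc(OC)c1O | intermediate
10 | 4-{[(2R)-1-(3,5-dimethoxy-4-oxocyclohexa-2,5-dien-1-ylidene)-3-hydroxypropan-2-yl]oxy}-3,5-dimethoxybenzoic acid (para-quinone methide, not isolated) | COC1=CC(=C[C@H](CO)Oc2c(OC)cc(C(=O)O)cc2OC)C=C(OC)C1=O | intermediate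
11 | 4-{[(2S)-1,3-dihydroxy-1-(4-hydroxy-3,5-dimethoxyphenyl)propan-2-yl]oxy}-3,5-dimethoxybenzoic acid, both C1 (C7) epimers (not isolated) | COc1cc(C(O)[C@H](CO)Oc2c(OC)cc(C(=O)O)cc2OC)cc(OC)c1O | intermediate
12 | 4-{[(2S)-3-hydroxy-1-(4-hydroxy-3,5-dimethoxyphenyl)-1-oxopropan-2-yl]oxy}-3,5-dimethoxybenzoic acid (CNP0511559.2) | COc1cc(C(=O)[C@H](CO)Oc2c(OC)cc(C(=O)O)cc2OC)cc(OC)c1O | target

## Step count and risks

Total step count: 6. Longest linear sequence: 5 steps (1 → 2 → 5 → 8 → 9 → 12, steps 1, 2, 4, 5 and 6); step 3 is a one-step branch.

**Step 6 (key step).**
- What may go wrong: the oxidized phenol may be diverted away from the quinone methide. Water may capture the ring-centred cation on the ring itself, followed by loss of methanol or of the whole side chain. The ring A–C7 or C7–C8 bond may cleave at the stage of alcohol 11. The anode may be passivated by phenol-derived films. Less likely, proton loss from C8 of 10 would tautomerize the quinone methide and destroy the stereocentre.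
- Fallback: from 9, the same oxygenation is done chemically, in two separately controlled stages, with 2,3-dichloro-5,6-dicyano-1,4-benzoquinone (DDQ). One equivalent in dioxane/water at room temperature removes hydride from C7 inside the phenol–quinone charge-transfer complex, so no free ring cation meets water, and the quinone methide is hydrated to 11, now isolated as the C7 epimer mixture. A second equivalent of DDQ in dioxane, a standard oxidant for para-hydroxybenzylic alcohols, then gives the ketone. The fallback leaves the route at 9 and returns at 12, and makes no compound outside the list.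

**Step 4 (Mitsunobu etherification).**
- What may go wrong: substitution at the unactivated secondary carbon by the di-ortho-methoxy phenoxide may be slow. That would let elimination of the oxyphosphonium ion towards the alkene conjugated with ring A compete, along with alkylation of the hydrazide by-product. Participation of the electron-rich ring A would erode the inversion.
- Fallback: the displacement is moved to a carbon activated by an ester. Grignard reagent 4 (from 2 as in step 2) opens purchased methyl (2S)-oxirane-2-carboxylate F1 at its CH2 carbon (CuI catalysis, −40 °C, inverse addition) to give methyl (2S)-3-[4-(benzyloxy)-3,5-dimethoxyphenyl]-2-hydroxypropanoate F2. Mitsunobu reaction of F2 with 7 (PPh3, DIAD), of the type routinely used for 2-aryloxy esters, gives with inversion benzyl 4-{[(2R)-3-[4-(benzyloxy)-3,5-dimethoxyphenyl]-1-methoxy-1-oxopropan-2-yl]oxy}-3,5-dimethoxybenzoate F3. NaBH4 in THF/MeOH reduces the activated alpha-aryloxy methyl ester beside the electron-rich benzoate to give benzyl 4-{[(2R)-1-hydroxy-3-[4-(benzyloxy)-3,5-dimethoxyphenyl]propan-2-yl]oxy}-3,5-dimethoxybenzoate F4. Hydrogenolysis of F4 as in step 5 returns to the route at 9.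

**Step 2 (Grignard formation and epoxide opening).**
- What may go wrong: magnesium insertion into the electron-rich bromide may be sluggish and accompanied by homocoupling. Bromide from the magnesium salts may open the epoxide in place of aryl transfer.
- Fallback: from 2, bromine–lithium exchange (n-BuLi, THF, −78 °C) gives [4-(benzyloxy)-3,5-dimethoxyphenyl]lithium F5. F5 opens epoxide 3 at the terminal carbon under BF3·OEt2 activation at −78 °C, with no magnesium halide and no copper, and returns to the route at 5.

## Further compounds

F0 | step 6 | none | none
F1 | step 4 | methyl (2S)-oxirane-2-carboxylate | COC(=O)[C@@H]1CO1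
F2 | step 4 | methyl (2S)-3-[4-(benzyloxy)-3,5-dimethoxyphenyl]-2-hydroxypropanoate | COc1cc(C[C@@H](C(=O)OC)O)cc(OC)c1OCc1ccccc1
F3 | step 4 | benzyl 4-{[(2R)-3-[4-(benzyloxy)-3,5-dimethoxyphenyl]-1-methoxy-1-oxopropan-2-yl]oxy}-3,5-dimethoxybenzoate | COc1cc(C[C@H](C(=O)OC)Oc2c(OC)cc(C(=O)OCc3ccccc3)cc2OC)cc(OC)c1OCc1ccccc1
F4 | step 4 | benzyl 4-{[(2R)-1-hydroxy-3-[4-(benzyloxy)-3,5-dimethoxyphenyl]propan-2-yl]oxy}-3,5-dimethoxybenzoate | COc1cc(C[C@H](CO)Oc2c(OC)cc(C(=O)OCc3ccccc3)cc2OC)cc(OC)c1OCc1ccccc1
F5 | step 2 | [4-(benzyloxy)-3,5-dimethoxyphenyl]lithium | [Li]c1cc(OC)c(OCc2ccccc2)c(OC)c1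
A1 | alternative 1 | benzyl 4-diazo-3,5-dioxocyclohexane-1-carboxylate | [N-]=[N+]=C1C(=O)CC(C(=O)OCc2ccccc2)CC1=O
A2 | alternative 1 | 1-[4-(benzyloxy)-3,5-dimethoxyphenyl]-1,3-bis[(tert-butyldimethylsilyl)oxy]propan-2-ol (configuration as in the SMILES) | COc1cc([C@@H](O[Si](C)(C)C(C)(C)C)[C@H](CO[Si](C)(C)C(C)(C)C)O)cc(OC)c1OCc1ccccc1
A3 | alternative 1 | O–H insertion product, 2-alkoxy-3-hydroxycyclohex-2-enone ether drawn as one enol tautomer | COc1cc([C@@H](O[Si](C)(C)C(C)(C)C)[C@H](CO[Si](C)(C)C(C)(C)C)OC2=C(O)CC(C(=O)OCc3ccccc3)CC2=O)cc(OC)c1OCc1ccccc1
A4 | alternative 2 | benzyl 4-{2-[(4R)-4-benzyl-2-oxo-1,3-oxazolidin-3-yl]-2-oxoethoxy}-3,5-dimethoxybenzoate | COc1cc(C(=O)OCc2ccccc2)cc(OC)c1OCC(=O)N1[C@H](Cc2ccccc2)COC1=O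
A5 | alternative 2 | 4-(benzyloxy)-3,5-dimethoxybenzaldehyde | COc1cc(C=O)cc(OC)c1OCc1ccccc1
A6 | alternative 2 | syn aldol adduct, (2R,3S) in the acyl chain, on the (4R)-4-benzyl oxazolidinone | COc1cc([C@H](O)[C@H](C(=O)N2[C@H](Cc3ccccc3)COC2=O)Oc2c(OC)cc(C(=O)OCc3ccccc3)cc2OC)cc(OC)c1OCc1ccccc1
A7 | alternative 3 | tert-butyl 4-{[(2S)-3-[(tert-butyldimethylsilyl)oxy]-1-oxo-1-(phenylsulfanyl)propan-2-yl]oxy}-3,5-dimethoxybenzoate | O=C(Sc1ccccc1)[C@H](CO[Si](C)(C)C(C)(C)C)Oc1c(OC)cc(C(=O)OC(C)(C)C)cc1OC
A8 | alternative 3 | [3,5-dimethoxy-4-(methoxymethoxy)phenyl]boronic acid | COCOc1c(OC)cc(B(O)O)cc1OC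
A9 | alternative 3 | fully protected (S)-ketone: tert-butyl ester, silyl ether, methoxymethyl ether | COCOc1c(OC)cc(C(=O)[C@H](CO[Si](C)(C)C(C)(C)C)Oc2c(OC)cc(C(=O)OC(C)(C)C)cc2OC)cc1OC
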